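Late in the maple run, at 80.0 min, target stood at 19.8% of the charge despite 5.3 mM catalyst, and that number showed me what a forecast of these flasks would have to contain.

all flasks: gas phase 1.7 mM (held)

| run | starting material | catalyst | remark | time |
|---|---|---|---|---|
| birch | 0.010 M | 0.30 mM | run made earlier |  |
| maple | 0.010 M | 5.3 mM | run made earlier |  |
| elm | 0.0078 M | 1.5 mM | run made earlier |  |
| Sunday's | 0.040 M | 5.0 mM |  | 2.0 h |
| Tuesday's | 0.010 M | 1.5 mM |  | 2.0 h |
| Saturday's | 0.0060 M | 0.40 mM |  | 2.0 h |
| Thursday's | 0.0050 M | 3.0 mM |  | 2.0 h |
| Wednesday's | 0.0025 M | 5.0 mM |  | 2.0 h |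

| birch: time / min | birch: target / % | maple: time / min | maple: target / % | elm: time / min | elm: target / % |
|---|---|---|---|---|---|
| 6.00 | 0.6 | 8.00 | 1.5 | 6.00 | 0.3 |
| 12.0 | 0.5 | 20.0 | 6.3 | 12.0 | 2.1 |
| 25.0 | 0.2 | 40.0 | 11.5 | 25.0 | 4.3 |
| 40.0 | 1.5 | 60.0 | 16.0 | 40.0 | 7.5 |
| 80.0 | 3.9 | 80.0 | 19.8 | 80.0 | 14.9 |

(readings scatter by 0.5 percentage points)

- at the start none of the gas phase is in solution
- a reading or a percentage of target counts all its forms, free or not

* ranking by amount of target, in percent of the starting material charged, from high to low, at 2.0 h (Sunday's / Tuesday's / Saturday's / Thursday's / Wednesday's)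
* the amount of target, in percent of the starting material charged of the flask you put first, at 2.0 h
* the amount of target, in percent of the starting material charged of the flask you put last, at 2.0 h

I went through a run in slow motion. In the first instants no gas is in solution, and birch shows the wait: its reading at 25.0 min is 0.2%, less than the scatter of 0.5 percentage points. In the middle, with gas arriving, I expected a flask with gas to spare to behave like an enzyme at fixed cosubstrate, pseudo-first-order in starting material with a rate constant proportional to c(catalyst). Integrated, the fraction left is exp(−k·c(catalyst)·t), and the charge of starting material drops out.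

Birch's last reading, 3.9% on 0.30 mM catalyst, gave 0.0995 /mM/h. This is the catalyst clock k, the logarithm of charged over left, per unit of catalyst and of time; as a reading it carries the scatter.

The end of a run is where the clock can fail. For maple it gives 50.5%, far more than the flask read, so I took maple's mean rate of target over the whole run, the wait included, 1.49 mM/h, as a working ceiling on target made per hour: a guess from one run's readings, not a measured limit. My rule gave each flask the smaller of the clock's percentage and that rate times the time over c(starting material).

Wednesday's got 63.0%, its ceiling of 119% lying above the charge. Sunday's has the same clock but a ceiling of 7.42%. By the clock, Thursday's got 44.9%, Tuesday's 25.8% and Saturday's 7.65%, which put Saturday's barely above Sunday's.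

The forecast, on its own grounds, gave Wednesday's > Thursday's > Tuesday's > Saturday's > Sunday's, with 55% first and 7.5% last: “Percent yield then favours dilute substrate with high catalyst”. Its order was mine; its top lay below my figure.

The flasks gave Wednesday's > Thursday's > Tuesday's > Saturday's > Sunday's, with 65.9% first and 2.97% last.

    gas phase ⇌ dissolved gas, rate k1*(csat - [dissolved gas]) (kL = 1.60 /h)
    starting material + dissolved gas + catalyst → catalyst + target (k = 2.50 × 10⁵ /M²/h)
    crystals ⇌ target, rate k3*(cs3 - [target]) while solid is left; crystals form when [target] > cs3 (solubility = 7.50 mM, k = 31.0 /h)
    starting material ⇌ dormant form (K = 0.470, k = 11.0 /h)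
    starting material + target → side product (k = 95.0 /M/h)

Wednesday's came in 2.9 points above the clock's figure, and Sunday's fell below my ceiling. For a flask like Wednesday's with 0.0085 M catalyst, the clock says 81.6%, and that flask gave 78.1%. In Wednesday's at 2.00 h, dissolved gas was made 1.53 times faster than it was used up, each step taken net, and it stood at 0.00115 M, far above the 9.69 × 10⁻⁵ M in Sunday's.

(Readings and results were generated by integration on assumed constants, noise included.)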